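Start from Gu: in the larch run it rises as Eb falls, and at 80.0 s the two sum to 99.9%, so count Qi there as lost in the scatter.

all flasks: Eb 0.11 M
- larch: Xa 0.55 M; Ky 2.2 mM; Ek 0.95 mM; temperature 0 °C; run made earlier
- Saturday's: Xa 0.550 M; Ky 2.20 mM; Ek 1.9 mM; temperature 0 °C; time 4.0 min
- Friday's: Xa 0.550 M; Ky 2.20 mM; Ek 1.9 mM; temperature 50 °C; time 4.0 min
- Wednesday's: Xa 0.550 M; Ky 2.20 mM; Ek 1.9 mM; temperature 25 °C; time 4.0 min

- larch (time / s: Gu / %, Eb / %): 10.0: 2.2, 98.0; 12.0: 3.7, 97.3; 30.0: 11.3, 88.6; 80.0: 26.2, 73.7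

(standard deviation of a reading: 1 percentage point)

- reactions considered so far: Xa + Ek <-> Wa; Wa -> Ry; Ry -> Ve + Aj; Eb + Aj <-> Ze; Ze -> Ek + Gu; Gu -> Qi; Wa + Ky -> Xo
- the earlier runs do not show what temperature does; that part of a forecast is a guess
- no earlier run changes the charge of Ek; that part of a forecast is a guess

* the flask that comes out highest in amount of Gu, in percent of the Eb charged, or "all alike" when all lie within 1.5 percentage points (Saturday's / Friday's / Wednesday's / all alike)
* Gu at the end, in percent of the Eb charged, Saturday's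
* Gu at the end, in percent of the Eb charged, Friday's
* Gu at the end, in percent of the Eb charged, Wednesday's

Climb the ladder of times, fastest first. Start-up: at 10.0 s Gu lies 1.1 percentage points under the straight line to the last larch reading, about the scatter, so treat any lag as hidden. Round: Gu made per catalyst per second in the larch run, the turnover frequency N, reads 0.379 s⁻¹, which makes one round of Ek about 2.64 s.

Next comes Eb, the limiting reagent, since Xa is charged 5.00 times over. Assume that pace follows Ek, which is a guess. Saturday's then needs 2.54 min: this is the Eb clock tE, the Eb charge divided by N times the Ek charge, the time to pass the charge through the catalyst at steady pace. Saturday's clock is shorter than its 4.0 min, which offers 1.57 clocks.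

Last rung: Gu → Qi, unseen in the larch run. The written steps carry Eb on to Qi, so treat Gu as a way-station. For Saturday's, read Gu as the charge less Eb left less Qi. The earlier runs do not show what temperature does to these rungs.

The forecast puts Wednesday's highest: Saturday's 73% (58% to 86%), Friday's 72% (40% to 96%), Wednesday's 88% (65% to 98%). For Friday's it expects that “Gu → Qi probably gains substantially”. Differ on Saturday's: hold Gu above 73%, because its time exceeds its clock.

Saturday's gives 90.0%, Wednesday's 9.63% and Friday's 0%, so Saturday's comes out highest.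

    Xa + Ek ⇌ Wa (K = 1.60 L mol⁻¹, k = 42.0 L mol⁻¹ s⁻¹, Ea = 39.0 kJ mol⁻¹, ΔH = −2.00 kJ mol⁻¹)
    Wa → Ry (k = 19.0 s⁻¹, Ea = 64.0 kJ mol⁻¹)
    Ry → Ve + Aj (k = 0.910 s⁻¹, Ea = 66.0 kJ mol⁻¹)
    Eb + Aj ⇌ Ze (K = 15.0 L mol⁻¹, k = 330 L mol⁻¹ s⁻¹, Ea = 38.0 kJ mol⁻¹, ΔH = 6.00 kJ mol⁻¹)
    Ze → Ek + Gu (k = 1.30 s⁻¹, Ea = 60.0 kJ mol⁻¹)
    Gu → Qi (k = 5.90 × 10⁻⁴ s⁻¹, Ea = 77.0 kJ mol⁻¹)
    Wa + Ky → Xo (k = 1.60 L mol⁻¹ s⁻¹, Ea = 40.0 kJ mol⁻¹)
    (constants at 0 °C)

Wednesday's ends with Eb at 0% and Qi at 90.4%. Half of Saturday's clock is 1.27 min, and Saturday's reached half conversion in 1.32 min. Friday's, charged alike, reached it in 1.16 s, shorter than half that clock by a factor of 65.7.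

The earlier runs and the new flask were generated by integration from invented constants; scatter was added.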